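**Numbering and conventions.** Compounds are numbered 1–26 in the order they appear in the steps below, and these numbers are used in every section. Rings: A is the benzene ring carrying the ring ketone and the ether oxygen; B is the benzenoid ring of the tricycle; C is the partly saturated ring; D is the enolised diketone ring; E is the 2,6-dioxygenated phenyl ring. Carbons follow the pentane-1,5-dione chain of the open-chain intermediate 20: C1 bears ring E, C2 is the ring C methine, C3 the side-chain CH–CH3, C4 the CH2, C5 the ring A ketone carbon, and C1′ the benzylic CH–CH3. Naphthalene positions are always written as "naphthalene position n".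

## Analysis of the target

The target (C30H24O8) is a dihydrophenalenone: rings B, C and D share one central carbon, ring C carries ring E on its sp2 carbon C1, and a ten-membered ring runs from C1′ and C2 of ring C through C3, C4 and the C5 ketone to ring A and back to ring B through a diaryl ether oxygen. There are three contiguous stereocentres, C1′ (R), C2 (R) and C3 (S). On ring C the C1′ methyl group and the C2–C3 bond are trans, so the macrocyclic bridge lies on the face opposite the methyl group. Rings C and D form a quinone-methide-like vinylogous acid (ring D C=O, enol OH, exocyclic C1=C double bond), so C2–H is vinylogously acidic and C2 can equilibrate through the tautomeric naphthalene-1,3-diol. Five phenolic or enolic OH groups make the compound sensitive to base, to air and to strong acid. The hard parts are a stereotriad of acyclic type that ends up straddling ring C and the macrocycle, the strained ten-membered diaryl ether ketone, and a 1,3,6,8-tetraoxygenated naphthalene that must be differentiated at a single oxygen. The strategy rests on one feature: once ring C is opened at the bond between C1 and naphthalene position 8, C1′, C2 and C3 lie β and α to the C1 ketone and β to the C5 ketone, so they map onto a methyl nucleophile and two aryl enones.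

## Retrosynthetic reasoning

**26 to 24.** The six O–CH3 bonds are cut last, because methyl ethers are the only phenol protection that survives organozinc, hydrogenolysis, carbonate base and protic acid. The forward step has to cleave six aryl methyl ethers without touching the diaryl ether or the C5 ketone. It must also let the liberated naphthalenediol 25 settle into the quinone-methide tautomer, with C2 protonated cis to the C1′ methyl group.

**24 to 22.** Ring C is opened at the bond between C1 and naphthalene position 8. This is the one ring bond that a ketone and an electron-rich arene can form by themselves, and cutting it turns the tricycle back into an intact naphthalene, so ring D never has to be built. The forward reaction is a peri cyclodehydration, which needs the C1 ketone still flanked by methyl ethers (twisted and electrophilic) and the naphthalene still activated by its 5- and 7-methoxy groups.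

**22 to 21 to 20.** The macrocycle is cut at the ring A carbon–oxygen bond. The ether oxygen is already on the naphthalene, and the ring A carbon sits ortho to the C5 ketone, so a fluoride there can be displaced. This leaves the open-chain 1,5-diketone 21 and, one protecting group earlier, its benzyl ether 20. The forward closure has to form a ten-membered ring under base without enolising the diketone.

**20 to 12, 18 and 17.** The C1′–CH3 bond and the C2–C3 bond are cut together. Both lie on the same enolate: methyl addition to the enone of 12 creates it and the enone 17 consumes it. The cut removes all three stereocentres at once and leaves two flat enones and dimethylzinc 18. The forward step must set C1′ absolutely, C2 relative to C1′, and C3 relative to C2.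

**12 to 9 and 10.** The enone double bond is cut by a retro-aldol condensation into the naphthaldehyde 9 and the methyl ketone 10, which has only one enolisable side.

**9 to 5 to 1.** The benzyl ether is traced to the phenol 8, which comes from the tetramethyl ether 7 by removing the one methyl group that sits ortho to the formyl group. The formyl group goes on the symmetric tetramethoxynaphthalene 5 at its most nucleophilic α-position. The second ring of 5 is cut at the bond formed by an intramolecular Claisen condensation of the keto ester 3, which comes from 2 and the commercial acid 1 by ring acylation. Symmetry in 5 removes any regiochemical question until the formylation.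

**17 to 13 and 14.** The aryl ketone is cut at the aryl–carbonyl bond into the aryllithium 15 from 13 and the E aldehyde 14, through alcohol 16. This fixes the E geometry that the Michael step needs.

## Alternatives that were turned down

**Alternative 1:** Ring D is removed last. The two C–C(=O) bonds that tie it to the styrenic carbon of ring C and to the peri carbon of ring B are cut, leaving the macrocyclic aryl-dihydronaphthalene A1 and malonyl dichloride A2. In the forward step a stoichiometric Lewis acid would acylate both CH positions with A2 and give the tetra-O-methyl ether A3 with ring D as its enol.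
- For it: ring D arrives in two bonds at the final oxidation level, and C2 is never flattened. On that point it is stronger than the chosen end game, which passes through the C1=C2 alkene 24.
- Against it: A1 offers several better nucleophiles than the wanted pair. Ring E is a 1,3-dimethoxybenzene with free activated positions, ring B has a second site between its two oxygens, and the trisubstituted styrene tends under Lewis acid to add chloride or shift its double bond toward C2. Ethers ortho to the C5 ketone can be lost as well.
- Comparison: A1 must already hold the macrocycle and all three stereocentres, so this step says nothing about where they come from. The chosen route starts from a naphthalene, so the ring D carbons never need regioselective introduction, and it offers a stereotriad-forming step in exchange for the less elegant C2 reset.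

**Alternative 2:** The C4–C5 and C5–ring A bonds are cut with excision of the carbonyl carbon, giving the isopropenyl diaryl ether iodide A4 and carbon monoxide A5. In the forward step a dialkylborane hydroborates the isopropenyl group, and palladium catalysis then joins the alkylborane, A5 and the aryl iodide to close the ten-membered ketone A1.
- For it: the diaryl ether is made early and intermolecularly, and the macrocycle closes under near-neutral conditions with no enolisable 1,5-diketone present. This is stronger than the chosen closure by fluoride displacement next to a twisted, weakly activating ketone.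
- Against it: C3 is created in the hydroboration of a 1,1-disubstituted alkene, with only acyclic 1,2-induction from C2 to control it. The acyl-palladium closure competes with direct alkyl–aryl coupling to a nine-membered ring and with β-hydride elimination. The iodide is flanked by two ortho oxygens. The product A1 still lacks ring D, so the acylation problem of alternative 1 follows.
- Comparison: the chosen route sets C3 in the same step as C1′ and C2 through a defined enolate–enone topology, and it has ring D in place from the first step.

**Alternative 3:** Rings B and D are cut together in a polyketide manner back to the ring C cyclohexenone A6, which carries a dioxinone-masked ketoacyl chain and an acetyl group. In the forward step, heating with an alcohol and then alkoxide unveils a diketo ester chain. Its ester-flanked CH2 condenses on the ring C ketone to close ring B, and the acetyl CH3 attacks the ester to close ring D, giving the tricyclic core A7.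
- For it: two rings and the whole oxygenation pattern form in one operation, with free phenols and ring D already in its final tautomer. It is clearly stronger than the chosen route in protecting-group economy and avoids a six-fold ether cleavage.
- Against it: A6 already contains C1′, C2 and C3 plus an epimerisable acyl-bearing carbon, so the key step builds no stereocentre. Alkoxide endangers C2, which is the γ-position of the ring C enone. The unveiled chain can lactonise to a pyranone or condense on the acetyl group. From A7 the macrocycle still has to be made from a vinyl group and one of two free ring B phenols.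
- Comparison: the chosen route makes the stereotriad from achiral components in one step and carries both macrocycle termini from that step onward.

Key step: step 10

## Route

Assumption 1: the quinone-methide tautomer drawn for the target, with sp3 C2, is taken as the stable tautomer, and C2 trans to the C1′ methyl group as the thermodynamically preferred configuration.
Assumption 2: the phosphoramidite antipode used is the one that delivers methyl to the Re face of the β-carbon of 12; both antipodes are accessible.

Step 1
Reactants: 1 3,5-dimethoxyphenylacetic acid
Product: 2 methyl 2-(3,5-dimethoxyphenyl)acetate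
Conditions: MeOH, H2SO4 (cat.), reflux
Reagents that add atoms: methanol, CO
Why: Fischer esterification; the ester serves as the acyl acceptor of the later Claisen ring closure.

Step 2
Reactants: 2 methyl 2-(3,5-dimethoxyphenyl)acetate
Product: 3 methyl 2-(2-acetyl-3,5-dimethoxyphenyl)acetate
Conditions: AcCl, SnCl4, CH2Cl2, 0 °C
Reagents that add atoms: acetyl chloride, CC(=O)Cl
Why: Friedel–Crafts acylation; attack should occur para to one methoxy group and ortho to the other, next to the CH2 group, because the site between the two methoxy groups is more hindered, and the mild Lewis acid spares the ethers.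

Step 3
Reactants: 3 methyl 2-(2-acetyl-3,5-dimethoxyphenyl)acetate
Product: 5 1,3,6,8-tetramethoxynaphthalene, via 6,8-dimethoxynaphthalene-1,3-diol 4 (not isolated)
Conditions: NaOMe, MeOH, reflux, N2; evaporate; Me2SO4, acetone, reflux
Reagents that add atoms: dimethyl sulfate, COS(=O)(=O)OC
Why: Intramolecular Claisen (Dieckmann-type) condensation of the acetyl enolate on the ester closes the second ring, which aromatises to the diolate of 4; the air-sensitive diolate is O-methylated directly in a Williamson etherification.

Step 4
Reactants: 5 1,3,6,8-tetramethoxynaphthalene
Product: 7 2,4,5,7-tetramethoxy-1-naphthaldehyde, via aryl iminium chloride 6 (not isolated)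
Conditions: POCl3 (1.1 equiv), DMF, 0 → 60 °C; then H2O
Reagents that add atoms: N,N-dimethylformamide, CN(C)C=O; water, O
Why: Vilsmeier–Haack formylation; the α-position para to one methoxy group and ortho to another is the most nucleophilic site of the symmetric naphthalene, and the deactivated iminium 6 should resist a second formylation.

Step 5
Reactants: 7 2,4,5,7-tetramethoxy-1-naphthaldehyde
Product: 8 2-hydroxy-4,5,7-trimethoxy-1-naphthaldehyde
Conditions: BCl3 (1.2 equiv), CH2Cl2, −78 → 0 °C; then H2O
Reagents that add atoms: none
Why: Chelation-directed ether cleavage; BCl3 bridges the formyl oxygen and the neighbouring methoxy oxygen, so only the ether ortho to the aldehyde should be dealkylated.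

Step 6
Reactants: 8 2-hydroxy-4,5,7-trimethoxy-1-naphthaldehyde
Product: 9 2-(benzyloxy)-4,5,7-trimethoxy-1-naphthaldehyde
Conditions: BnBr, K2CO3, DMF, 60 °C
Reagents that add atoms: benzyl bromide, BrCc1ccccc1
Why: Williamson etherification; the benzyl group marks the one oxygen that later becomes the macrocyclic ether and is removable without touching methyl ethers or the aryl fluoride.

Step 7
Reactants: 9 2-(benzyloxy)-4,5,7-trimethoxy-1-naphthaldehyde; 10 2′,6′-dimethoxyacetophenone
Product: 12 (E)-3-[2-(benzyloxy)-4,5,7-trimethoxynaphthalen-1-yl]-1-(2,6-dimethoxyphenyl)prop-2-en-1-one, via β-hydroxy ketone 11 (not isolated)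
Conditions: KOH (aq., 50 mol%), EtOH/THF, rt → 50 °C
Reagents that add atoms: none
Why: Claisen–Schmidt condensation; 10 enolises on one side only, 9 cannot enolise, and E1cB dehydration of 11 should give the E enone.

Step 8
Reactants: 13 3-fluoroanisole; 14 (E)-but-2-enal
Product: 16 (E)-1-(2-fluoro-6-methoxyphenyl)but-2-en-1-ol (racemic), via aryllithium 15 (not isolated)
Conditions: n-BuLi, THF, −78 °C; then 14, −78 °C; aq. NH4Cl
Reagents that add atoms: none
Why: Directed ortho-metalation at the carbon flanked by fluorine and methoxy, then 1,2-addition of the hard aryllithium to the enal; −78 °C prevents aryne formation and the E alkene comes from 14.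

Step 9
Reactants: 16 (E)-1-(2-fluoro-6-methoxyphenyl)but-2-en-1-ol
Product: 17 (E)-1-(2-fluoro-6-methoxyphenyl)but-2-en-1-one
Conditions: MnO2 (excess), CH2Cl2, rt
Reagents that add atoms: none
Why: MnO2 oxidation of an allylic, benzylic alcohol; the neutral conditions should leave the E alkene in place and unconjugated.

Step 10
Reactants: 12 (E)-3-[2-(benzyloxy)-4,5,7-trimethoxynaphthalen-1-yl]-1-(2,6-dimethoxyphenyl)prop-2-en-1-one; 18 dimethylzinc; 17 (E)-1-(2-fluoro-6-methoxyphenyl)but-2-en-1-one
Product: 20 (2R,3S)-2-[(1R)-1-[2-(benzyloxy)-4,5,7-trimethoxynaphthalen-1-yl]ethyl]-1-(2,6-dimethoxyphenyl)-5-(2-fluoro-6-methoxyphenyl)-3-methylpentane-1,5-dione, via methylzinc Z-enolate 19 (not isolated)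
Conditions: Cu(OTf)2 (5 mol%), BINOL/bis(1-phenylethyl)amine phosphoramidite (10 mol%), 18 (1.2 equiv), toluene, −20 → 0 °C; then 17 (1.3 equiv), −20 → 0 °C; aq. NH4Cl
Reagents that add atoms: none
Why: 18 reduces Cu(OTf)2 to a monovalent copper phosphoramidite complex, which takes up methyl, binds the s-cis enone of 12 as a π-complex and delivers methyl to the β-carbon C1′ through a trivalent copper intermediate and reductive elimination, leaving the Z zinc enolate 19. The closest known reaction type is the copper/phosphoramidite-catalysed enantioselective 1,4-addition of dialkylzinc reagents to chalcones with trapping of the zinc enolate by a second Michael acceptor. No ring closes. C1′ is set by the ligand, whose pocket should expose only the Re face of the β-carbon to methyl, giving R. C2 is set by allylic 1,3-strain in 19: the C1′–H bond lies in the enolate plane beside the O–Zn group, so naphthyl and methyl shield opposite faces and 17 should approach past the methyl group, anti to the naphthyl group, on the Re face of the enolate carbon (R). C3 is set by the topology of the Michael step: the Z enolate and the s-cis E enone 17 should combine through a closed, zinc-bridged transition state that joins the enolate Re face to the Si face of the enone β-carbon, which is the anti C2/C3 arrangement (S). The step needs 1,4- over 1,2-addition, which the two ortho substituents on each aroyl ring secure, and methyl transfer to 12 only, which is secured by adding 17 after 12 is consumed and by keeping 18 near one equivalent; low temperature and the small excess of 17 should hold back a second Michael addition of the product enolate.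

Step 11
Reactants: 20 benzyl ether diketone (as named in step 10)
Product: 21 (2R,3S)-1-(2,6-dimethoxyphenyl)-5-(2-fluoro-6-methoxyphenyl)-2-[(1R)-1-(2-hydroxy-4,5,7-trimethoxynaphthalen-1-yl)ethyl]-3-methylpentane-1,5-dione
Conditions: H2 (1 atm), Pd/C, EtOAc, rt
Reagents that add atoms: none
Why: Hydrogenolysis of the benzyl aryl ether; the aryl fluoride, the hindered aryl ketones and the methyl ethers should be inert at one atmosphere.

Step 12
Reactants: 21 naphthol diketone (as named in step 11)
Product: 22 macrocyclic diketone: the naphthalene 2-oxygen of 21 bonded to the ring A carbon that carried fluorine, closing the ten-membered ring (C1′ R, C2 R, C3 S)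
Conditions: Cs2CO3 (3 equiv), DMF, 80 °C, 0.002 M, slow addition
Reagents that add atoms: none
Why: Intramolecular nucleophilic aromatic substitution; the naphthoxide attacks the fluoride ortho to the C5 ketone, whose carbonyl stabilises the Meisenheimer intermediate, and high dilution favours ring closure over dimers. Hemiketal formation between the naphthol and the C1 ketone is reversible under base and should not drain material.

Step 13
Reactants: 22 macrocyclic diketone
Product: 24 hexa-O-methyl 1H-phenalene macrocycle with a C1=C2 double bond (C1′ R, C3 S), via tertiary carbinol 23 (not isolated)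
Conditions: MeSO3H, CH2Cl2, 0 °C → rt
Reagents that add atoms: none
Why: Friedel–Crafts hydroxyalkylation of the protonated C1 ketone by naphthalene position 8 (ortho and para to methoxy groups, peri to the chain) closes six-membered ring C, and the doubly benzylic cation from 23 loses its only β-hydrogen, at C2, in a Bradsher-type cyclodehydration. C2 is flattened here and is set again in step 14; C1′ and C3 are not touched.

Step 14
Reactants: 24 hexa-O-methyl 1H-phenalene macrocycle
Product: 26 CNP0225737.1 (C1′ R, C2 R, C3 S), via hexahydroxy naphthalene tautomer 25 (not isolated)
Conditions: BBr3 (12 equiv), CH2Cl2, −78 °C → rt; then MeOH/H2O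
Reagents that add atoms: none
Why: Lewis-acid SN2 demethylation of all six aryl methyl ethers, with the diaryl ether and the C5 ketone expected to stay intact. The naphthalene-1,3-diol 25 should tautomerise to the vinylogous acid by protonation at C2; under the equilibrating acidic conditions the proton should end cis to the C1′ methyl group, which puts the macrocyclic bridge and that methyl group trans and pseudoaxial and restores R at C2.

## Compound list

1 | 3,5-dimethoxyphenylacetic acid | COc1cc(CC(=O)O)cc(OC)c1 | starting material
2 | methyl 2-(3,5-dimethoxyphenyl)acetate | COC(=O)Cc1cc(OC)cc(OC)c1 | intermediate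
3 | methyl 2-(2-acetyl-3,5-dimethoxyphenyl)acetate | COC(=O)Cc1cc(OC)cc(OC)c1C(C)=O | intermediate
4 | 6,8-dimethoxynaphthalene-1,3-diol (present as its disodium salt) | COc1cc(OC)c2c(O)cc(O)cc2c1 | intermediate
5 | 1,3,6,8-tetramethoxynaphthalene | COc1cc(OC)c2c(OC)cc(OC)cc2c1 | intermediate
6 | N,N-dimethyl(2,4,5,7-tetramethoxynaphthalen-1-yl)methaniminium chloride | C[N+](C)=Cc1c(OC)cc(OC)c2c(OC)cc(OC)cc12.[Cl-] | intermediate
7 | 2,4,5,7-tetramethoxy-1-naphthaldehyde | O=Cc1c(OC)cc(OC)c2c(OC)cc(OC)cc12 | intermediate
8 | 2-hydroxy-4,5,7-trimethoxy-1-naphthaldehyde | O=Cc1c(O)cc(OC)c2c(OC)cc(OC)cc12 | intermediate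
9 | 2-(benzyloxy)-4,5,7-trimethoxy-1-naphthaldehyde | O=Cc1c(OCc2ccccc2)cc(OC)c2c(OC)cc(OC)cc12 | intermediate
10 | 2′,6′-dimethoxyacetophenone | CC(=O)c1c(OC)cccc1OC | starting material
11 | 3-[2-(benzyloxy)-4,5,7-trimethoxynaphthalen-1-yl]-1-(2,6-dimethoxyphenyl)-3-hydroxypropan-1-one (racemic) | COc1cccc(OC)c1C(=O)CC(O)c1c(OCc2ccccc2)cc(OC)c2c(OC)cc(OC)cc12 | intermediate
12 | (E)-3-[2-(benzyloxy)-4,5,7-trimethoxynaphthalen-1-yl]-1-(2,6-dimethoxyphenyl)prop-2-en-1-one | COc1cccc(OC)c1C(=O)/C=C/c1c(OCc2ccccc2)cc(OC)c2c(OC)cc(OC)cc12 | intermediate
13 | 3-fluoroanisole | COc1cccc(F)c1 | starting material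
14 | (E)-but-2-enal | C/C=C/C=O | starting material
15 | (2-fluoro-6-methoxyphenyl)lithium | [Li]c1c(F)cccc1OC | intermediate
16 | (E)-1-(2-fluoro-6-methoxyphenyl)but-2-en-1-ol (racemic) | C/C=C/C(O)c1c(F)cccc1OC | intermediate
17 | (E)-1-(2-fluoro-6-methoxyphenyl)but-2-en-1-one | C/C=C/C(=O)c1c(F)cccc1OC | intermediate
18 | dimethylzinc | C[Zn]C | starting material
19 | methylzinc (Z)-enolate of the C1 ketone after methyl addition (C1′ R) | C[Zn]O/C(c1c(OC)cccc1OC)=C\[C@@H](C)c1c(OCc2ccccc2)cc(OC)c2c(OC)cc(OC)cc12 | intermediate
20 | (2R,3S)-2-[(1R)-1-[2-(benzyloxy)-4,5,7-trimethoxynaphthalen-1-yl]ethyl]-1-(2,6-dimethoxyphenyl)-5-(2-fluoro-6-methoxyphenyl)-3-methylpentane-1,5-dione | C[C@@H](CC(=O)c1c(OC)cccc1F)[C@H]([C@@H](C)c1c(OCc2ccccc2)cc(OC)c2c(OC)cc(OC)cc12)C(=O)c1c(OC)cccc1OC | intermediate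
21 | (2R,3S)-1-(2,6-dimethoxyphenyl)-5-(2-fluoro-6-methoxyphenyl)-2-[(1R)-1-(2-hydroxy-4,5,7-trimethoxynaphthalen-1-yl)ethyl]-3-methylpentane-1,5-dione | C[C@@H](CC(=O)c1c(OC)cccc1F)[C@H]([C@@H](C)c1c(O)cc(OC)c2c(OC)cc(OC)cc12)C(=O)c1c(OC)cccc1OC | intermediate
22 | macrocyclic diketone, ten-membered diaryl ether ring, six OMe (C1′ R, C2 R, C3 S) | C[C@H]1CC(=O)c2c(OC)cccc2Oc2cc(OC)c3c(OC)cc(OC)cc3c2[C@H](C)[C@@H]1C(=O)c1c(OC)cccc1OC | intermediate
23 | ring C carbinol: 22 with naphthalene position 8 bonded to C1, C1 bearing OH and ring E (carbinol centre undefined) | C[C@H]1CC(=O)c2c(OC)cccc2Oc2cc(OC)c3c(OC)cc(OC)c4c3c2[C@H](C)[C@@H]1C4(O)c1c(OC)cccc1OC | intermediate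
24 | hexa-O-methyl 1H-phenalene macrocycle, C1=C2 double bond (C1′ R, C3 S) | C[C@H]1CC(=O)c2c(OC)cccc2Oc2cc(OC)c3c(OC)cc(OC)c4c3c2[C@H](C)C1=C4c1c(OC)cccc1OC | intermediate
25 | hexahydroxy 1H-phenalene tautomer of the target, C1=C2 double bond, naphthalene-1,3-diol ring D (C1′ R, C3 S) | C[C@H]1CC(=O)c2c(O)cccc2Oc2cc(O)c3c(O)cc(O)c4c3c2[C@H](C)C1=C4c1c(O)cccc1O | intermediate
26 | CNP0225737.1, pentahydroxy dihydrophenalenone macrocycle (C1′ R, C2 R, C3 S) | C[C@H]1CC(=O)c2c(O)cccc2Oc2cc(O)c3c4c2[C@H](C)[C@@H]1C(c1c(O)cccc1O)=C4C(O)=CC3=O | target

## Step count and weak points

Total: 14 steps. Longest linear sequence: 12 steps (steps 1–7 and 10–14 from 1); the enone 17 is made in a two-step branch.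

**Step 10 (key step).** The β-carbon of 12 carries a twisted, doubly ortho-substituted naphthyl group, so methyl transfer may be slow or poorly face-selective. The zinc enolate 19 may add too sluggishly to 17, so that simple protonation wins, or residual 18 with copper may methylate 17. Fallback, setting out from 12: the same copper-catalysed methyl addition is quenched with aqueous NH4Cl to isolate (R)-3-[2-(benzyloxy)-4,5,7-trimethoxynaphthalen-1-yl]-1-(2,6-dimethoxyphenyl)butan-1-one F1, which can be enriched by crystallisation. LDA in THF at −78 °C then gives its lithium (Z)-enolate F2, the geometry expected for a bulky aryl ketone. Kinetic Michael addition of this enolate to 17 at −78 °C should give the same anti adduct under the same 1,3-strain control, and the route is rejoined at 20.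

**Step 12.** The open-chain 1,5-diketone may enolise under carbonate, leading to retro-Michael cleavage or epimerisation at C2. The ring closure itself may lose to intermolecular etherification, since the twisted ketone activates the fluoride only weakly and the chain is flexible. Fallback, setting out from 20: ring C is closed first with TsOH in toluene at 80 °C, which leaves the benzyl ether in place, giving the benzyl-protected 1H-phenalene fluoro ketone F3. Hydrogenolysis with H2 and Pd/C then gives the naphthol F4. The fluoride displacement with Cs2CO3 in DMF is then run on this rigid substrate, which has no enolisable diketone, and the route is rejoined at 24.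

**Step 13.** Inside the macrocycle the hindered C1 ketone may fail to reach naphthalene position 8. The two ketones may instead equilibrate to hemiketal or pyran forms, or the reaction may stall at carbinol 23 because the C2–H bond is poorly aligned for elimination. Fallback, setting out from 22: BBr3 cleaves the six methyl ethers first, giving the hexahydroxy macrocyclic diketone F5. Its naphthalene-1,3-diol is a much stronger carbon nucleophile and should condense with the C1 ketone in HCl/AcOH directly to the quinone methide, without passing through the C1=C2 alkene. The route is rejoined at 26.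

**Step 14.** The six-fold cleavage may stop short at the hindered or peri ethers. Forcing it exposes the electron-rich styrene of 24 to HBr addition or cationic oligomerisation, and C2 may be protonated on the wrong face or the naphthalenediol tautomer may persist. Fallback, setting out from 24: the ring D ethers are removed hydrolytically first, with aqueous HCl in dioxane at 80 °C. Protonation at C2 gives the stabilised cation, water adds at the methoxy-bearing ring D carbon, and the resulting vinylogous ester hydrolyses, giving the tetra-O-methyl ether of the target F6 with C2 already equilibrated. BBr3 then has to cleave only the four remaining ethers on a substrate without the styrene, and the route is rejoined at 26.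

## Further compounds

F1 | step 10 | (R)-3-[2-(benzyloxy)-4,5,7-trimethoxynaphthalen-1-yl]-1-(2,6-dimethoxyphenyl)butan-1-one | C[C@H](CC(=O)c1c(OC)cccc1OC)c1c(OCc2ccccc2)cc(OC)c2c(OC)cc(OC)cc12
F2 | step 10 | lithium (Z)-enolate of F1 | [Li]O/C(c1c(OC)cccc1OC)=C\[C@@H](C)c1c(OCc2ccccc2)cc(OC)c2c(OC)cc(OC)cc12
F3 | step 12 | benzyl-protected 1H-phenalene fluoro ketone, C1=C2 double bond (C1′ R, C3 S) | C[C@@H](CC(=O)c1c(OC)cccc1F)C1=C(c2c(OC)cccc2OC)c2c(OC)cc(OC)c3c(OC)cc(OCc4ccccc4)c(c23)[C@@H]1C
F4 | step 12 | 1H-phenalene fluoro ketone with free naphthol (C1′ R, C3 S) | C[C@@H](CC(=O)c1c(OC)cccc1F)C1=C(c2c(OC)cccc2OC)c2c(OC)cc(OC)c3c(OC)cc(O)c(c23)[C@@H]1C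
F5 | step 13 | hexahydroxy macrocyclic diketone (C1′ R, C2 R, C3 S) | C[C@H]1CC(=O)c2c(O)cccc2Oc2cc(O)c3c(O)cc(O)cc3c2[C@H](C)[C@@H]1C(=O)c1c(O)cccc1O
F6 | step 14 | tetra-O-methyl ether of the target (ring A, ring B and both ring E methoxy groups kept; same structure as A3) | C[C@H]1CC(=O)c2c(OC)cccc2Oc2cc(OC)c3c4c2[C@H](C)[C@@H]1C(c1c(OC)cccc1OC)=C4C(O)=CC3=O
A1 | alternative 1 | macrocyclic aryl-dihydronaphthalene ketone lacking ring D (also the product of alternative 2) | C[C@H]1CC(=O)c2c(OC)cccc2Oc2cc(OC)cc3c2[C@H](C)[C@@H]1C(c1c(OC)cccc1OC)=C3
A2 | alternative 1 | malonyl dichloride | O=C(Cl)CC(=O)Cl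
A3 | alternative 1 | tetra-O-methyl ether of the target | C[C@H]1CC(=O)c2c(OC)cccc2Oc2cc(OC)c3c4c2[C@H](C)[C@@H]1C(c1c(OC)cccc1OC)=C4C(O)=CC3=O
A4 | alternative 2 | isopropenyl dihydronaphthalene carrying the 2-iodo-3-methoxyphenyl ether | COc1cccc(Oc2cc(OC)cc3c2[C@H](C)[C@@H](C(C)=C)C(c2c(OC)cccc2OC)=C3)c1I
A5 | alternative 2 | carbon monoxide | [C-]#[O+]
A6 | alternative 3 | ring C cyclohexenone with acetyl group and dioxinone-masked ketoacyl chain | CC1(C)OC(=O)C=C(CC(=O)C2[C@H](C)[C@@H]([C@@H](C)C=C)C(c3c(OC)cccc3OC)=C(C(C)=O)C2=O)O1
A7 | alternative 3 | tricyclic core with rings B, C and D | Oc1cc(O)c2c3c1[C@H](C)[C@@H]([C@@H](C)C=C)C(c1c(OC)cccc1OC)=C3C(O)=CC2=O
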